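**Retrosynthetic overview**
- The target comes from a penta-TIPS ether by fluoride desilylation; the stilbene C=C is cut by a Heck disconnection into a 5-bromo-2,3-diaryl-2,3-dihydrobenzofuran and 3,5-bis(silyloxy)styrene.
- The dihydrofuran ring is the only ring built (all benzene rings are bought). Its C2–C3 bond is made by intermolecular Michael addition of a chiral benzylic sulfonium ylide to an o-quinone methide, and its O1–C2 bond by SN2 closure in the same flask.
- The o-quinone methide comes from a sulfone, made from a diaryl carbinol (5-bromosalicylaldehyde + aryl Grignard). The ylide comes from isothiocineole and 4-(silyloxy)benzyl bromide.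

Assumption: the benzylide of (1R,4R,5R)-isothiocineole is attacked on the ylide face remote from the CMe2 bridge, which leads to the (2S,3S) series; this sense is model-derived and, if the first run shows the opposite, the (1S,4S,5S) sulfide is used with nothing else changed.

**Step 1**
Reactants: 1 5-bromobenzene-1,3-diol
Product: 2 1-bromo-3,5-bis(triisopropylsilyloxy)benzene
Conditions: TIPSCl (2.3 equiv), imidazole, DMF, rt
Reagents that add atoms: chlorotriisopropylsilane, CC(C)[Si](Cl)(C(C)C)C(C)C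
Why: Silyl ether protection of both phenols; TIPS ethers survive the Grignard, carbonate and Pd steps and are removed by fluoride at the end.

**Step 2**
Reactants: 2 1-bromo-3,5-bis(triisopropylsilyloxy)benzene; 3 5-bromo-2-hydroxybenzaldehyde
Product: 5 rac-4-bromo-2-{[3,5-bis(triisopropylsilyloxy)phenyl](hydroxy)methyl}phenol, via arylmagnesium bromide 4 (not isolated)
Conditions: 2 (2.3 equiv), Mg, I2 (cat.), THF, 50 °C; then 3 (1.0 equiv), 0 °C → rt; aq NH4Cl
Reagents that add atoms: none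
Why: Grignard addition to the aldehyde (the first equivalent only deprotonates the phenol, and the aryl bromide of 3 is inert); the carbinol centre is racemic and is erased in step 8.

**Step 3**
Reactants: 5 rac-4-bromo-2-{[3,5-bis(triisopropylsilyloxy)phenyl](hydroxy)methyl}phenol
Product: 6 rac-4-bromo-2-{[3,5-bis(triisopropylsilyloxy)phenyl](4-methylbenzenesulfonyl)methyl}phenol
Conditions: p-TolSO2H (1.3 equiv), CH2Cl2, rt
Reagents that add atoms: p-toluenesulfinic acid, Cc1ccc(cc1)S(=O)O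
Why: Acid-promoted SN1-type substitution through the o-hydroxybenzhydryl cation, trapped at sulfur, gives a bench-stable sulfone that releases the o-quinone methide under mild base.

**Step 4**
Reactants: 7 4-hydroxybenzaldehyde
Product: 8 4-(triisopropylsilyloxy)benzaldehyde
Conditions: TIPSCl, imidazole, DMF, rt
Reagents that add atoms: chlorotriisopropylsilane, CC(C)[Si](Cl)(C(C)C)C(C)C
Why: Silyl ether protection of the phenol, matching the other protecting groups for one final deprotection.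

**Step 5**
Reactants: 8 4-(triisopropylsilyloxy)benzaldehyde
Product: 9 [4-(triisopropylsilyloxy)phenyl]methanol
Conditions: NaBH4, MeOH, 0 °C
Reagents that add atoms: none
Why: Borohydride reduction of the aldehyde; the aryl silyl ether is untouched.

**Step 6**
Reactants: 9 [4-(triisopropylsilyloxy)phenyl]methanol
Product: 10 4-(triisopropylsilyloxy)benzyl bromide
Conditions: CBr4, PPh3, CH2Cl2, 0 °C; short silica plug, used at once
Reagents that add atoms: carbon tetrabromide, BrC(Br)(Br)Br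
Why: Appel bromination runs under neutral conditions, which the acid-labile, ionisation-prone p-silyloxybenzyl system tolerates.

**Step 7**
Reactants: 10 4-(triisopropylsilyloxy)benzyl bromide; 11 (1R,4R,5R)-4,7,7-trimethyl-6-thiabicyclo[3.2.1]octane (isothiocineole)
Product: 12 (1R,4R,5R,6R)-4,7,7-trimethyl-6-[4-(triisopropylsilyloxy)benzyl]-6-thiabicyclo[3.2.1]octan-6-ium tetrafluoroborate (benzyl on the exo lone pair of sulfur)
Conditions: NaBF4 (1.5 equiv), acetone, rt, dark
Reagents that add atoms: sodium tetrafluoroborate, [Na+].F[B-](F)(F)F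
Why: SN2 S-alkylation on the unhindered exo lone pair gives one sulfonium diastereomer, and anion metathesis to the non-nucleophilic BF4 salt prevents reversal.

**Step 8 (key step)**
Reactants: 6 rac-4-bromo-2-{[3,5-bis(triisopropylsilyloxy)phenyl](4-methylbenzenesulfonyl)methyl}phenol; 12 (1R,4R,5R,6R)-4,7,7-trimethyl-6-[4-(triisopropylsilyloxy)benzyl]-6-thiabicyclo[3.2.1]octan-6-ium tetrafluoroborate
Product: 16 (2S,3S)-5-bromo-3-[3,5-bis(triisopropylsilyloxy)phenyl]-2-[4-(triisopropylsilyloxy)phenyl]-2,3-dihydro-1-benzofuran, via o-quinone methide 13 (not isolated), via sulfonium ylide 14 (not isolated), via anti-betaine 15 (not isolated)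
Conditions: 12 (1.3 equiv), Cs2CO3 (3 equiv), MeCN–CH2Cl2 (1:1), −20 °C → rt; sulfide 11 recovered
Reagents that add atoms: none
Why: Base unmasks both partners and the ylide adds in a Michael (1,4-) fashion to the exocyclic carbon of the o-quinone methide, forming C2–C3, after which the phenoxide displaces the sulfide in a 5-exo-tet SN2 (Michael-initiated ring closure, formal [4+1]); C2 is set by attack on the ylide face remote from the CMe2 bridge followed by inversion in the closure, and C3 by the anti betaine that closes to the trans ring.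

**Step 9**
Reactants: 17 3,5-dihydroxybenzaldehyde
Product: 18 3,5-bis(triisopropylsilyloxy)benzaldehyde
Conditions: TIPSCl (2.3 equiv), imidazole, DMF, rt
Reagents that add atoms: chlorotriisopropylsilane, CC(C)[Si](Cl)(C(C)C)C(C)C
Why: Silyl ether protection of both phenols before the basic Wittig step.

**Step 10**
Reactants: 18 3,5-bis(triisopropylsilyloxy)benzaldehyde
Product: 19 1-ethenyl-3,5-bis(triisopropylsilyloxy)benzene
Conditions: Ph3PCH3Br, KOtBu, THF, 0 °C → rt
Reagents that add atoms: methyltriphenylphosphonium bromide, C[P+](c1ccccc1)(c1ccccc1)c1ccccc1.[Br-]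
Why: Wittig methylenation of a non-enolisable aryl aldehyde is clean, and aryl TIPS ethers tolerate the ylide.

**Step 11**
Reactants: 16 (2S,3S)-5-bromo-3-[3,5-bis(triisopropylsilyloxy)phenyl]-2-[4-(triisopropylsilyloxy)phenyl]-2,3-dihydro-1-benzofuran; 19 1-ethenyl-3,5-bis(triisopropylsilyloxy)benzene
Product: 20 (2S,3S)-3-[3,5-bis(triisopropylsilyloxy)phenyl]-5-{(E)-2-[3,5-bis(triisopropylsilyloxy)phenyl]ethenyl}-2-[4-(triisopropylsilyloxy)phenyl]-2,3-dihydro-1-benzofuran
Conditions: 19 (1.5 equiv), Pd2(dba)3 (2.5 mol%), [HP(t-Bu)3]BF4 (6 mol%), Cy2NMe, dioxane, 80 °C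
Reagents that add atoms: none
Why: Mizoroki–Heck coupling gives the E-stilbene by syn insertion and syn β-hydride elimination; the amine base does not touch the silyl ethers or the C2/C3 centres.

**Step 12**
Reactants: 20 (2S,3S)-3-[3,5-bis(triisopropylsilyloxy)phenyl]-5-{(E)-2-[3,5-bis(triisopropylsilyloxy)phenyl]ethenyl}-2-[4-(triisopropylsilyloxy)phenyl]-2,3-dihydro-1-benzofuran
Product: 21 (2S,3S)-trans-delta-viniferin
Conditions: TBAF (6 equiv), AcOH (6 equiv), THF, 0 °C → rt, under Ar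
Reagents that add atoms: none
Why: Fluoride desilylation of the five aryl silyl ethers, buffered with acetic acid so that neither acid-induced C2 ionisation nor phenoxide oxidation can occur.

**Compound list**
1 | 5-bromobenzene-1,3-diol | Oc1cc(O)cc(Br)c1 | starting material
2 | 1-bromo-3,5-bis(triisopropylsilyloxy)benzene | CC(C)[Si](Oc1cc(Br)cc(O[Si](C(C)C)(C(C)C)C(C)C)c1)(C(C)C)C(C)C | intermediate
3 | 5-bromo-2-hydroxybenzaldehyde | O=Cc1cc(Br)ccc1O | starting material
4 | [3,5-bis(triisopropylsilyloxy)phenyl]magnesium bromide | Br[Mg]c1cc(O[Si](C(C)C)(C(C)C)C(C)C)cc(O[Si](C(C)C)(C(C)C)C(C)C)c1 | intermediate (not isolated)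
5 | rac-4-bromo-2-{[3,5-bis(triisopropylsilyloxy)phenyl](hydroxy)methyl}phenol | Oc1ccc(Br)cc1C(O)c1cc(O[Si](C(C)C)(C(C)C)C(C)C)cc(O[Si](C(C)C)(C(C)C)C(C)C)c1 | intermediate
6 | rac-4-bromo-2-{[3,5-bis(triisopropylsilyloxy)phenyl](4-methylbenzenesulfonyl)methyl}phenol | Cc1ccc(cc1)S(=O)(=O)C(c1cc(Br)ccc1O)c1cc(O[Si](C(C)C)(C(C)C)C(C)C)cc(O[Si](C(C)C)(C(C)C)C(C)C)c1 | intermediate
7 | 4-hydroxybenzaldehyde | O=Cc1ccc(O)cc1 | starting material
8 | 4-(triisopropylsilyloxy)benzaldehyde | CC(C)[Si](Oc1ccc(C=O)cc1)(C(C)C)C(C)C | intermediate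
9 | [4-(triisopropylsilyloxy)phenyl]methanol | CC(C)[Si](Oc1ccc(CO)cc1)(C(C)C)C(C)C | intermediate
10 | 4-(triisopropylsilyloxy)benzyl bromide | CC(C)[Si](Oc1ccc(CBr)cc1)(C(C)C)C(C)C | intermediate
11 | (1R,4R,5R)-4,7,7-trimethyl-6-thiabicyclo[3.2.1]octane (isothiocineole) | C[C@@H]1CC[C@@H]2C[C@H]1SC2(C)C | starting material
12 | (1R,4R,5R,6R)-4,7,7-trimethyl-6-[4-(triisopropylsilyloxy)benzyl]-6-thiabicyclo[3.2.1]octan-6-ium tetrafluoroborate | C[C@@H]1CC[C@@H]2C[C@H]1[S@@+](Cc1ccc(O[Si](C(C)C)(C(C)C)C(C)C)cc1)C2(C)C.F[B-](F)(F)F | intermediate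
13 | 4-bromo-6-{[3,5-bis(triisopropylsilyloxy)phenyl]methylidene}cyclohexa-2,4-dien-1-one (o-quinone methide; exocyclic C=C geometry not defined) | O=C1C=CC(Br)=CC1=Cc1cc(O[Si](C(C)C)(C(C)C)C(C)C)cc(O[Si](C(C)C)(C(C)C)C(C)C)c1 | intermediate (not isolated)
14 | sulfonium ylide of 12 (benzylic carbanion on sulfur; bicyclic part as in 12) | C[C@@H]1CC[C@@H]2C[C@H]1[S@@+]([CH-]c1ccc(O[Si](C(C)C)(C(C)C)C(C)C)cc1)C2(C)C | intermediate (not isolated)
15 | anti-betaine: 4-bromo-2-{(1S,2R)-1-[3,5-bis(triisopropylsilyloxy)phenyl]-2-[4-(triisopropylsilyloxy)phenyl]-2-[(1R,4R,5R)-4,7,7-trimethyl-6-thiabicyclo[3.2.1]octan-6-ium-6-yl]ethyl}phenolate | C[C@@H]1CC[C@@H]2C[C@H]1[S@@+]([C@@H](c1ccc(O[Si](C(C)C)(C(C)C)C(C)C)cc1)[C@@H](c1cc(O[Si](C(C)C)(C(C)C)C(C)C)cc(O[Si](C(C)C)(C(C)C)C(C)C)c1)c1cc(Br)ccc1[O-])C2(C)C | intermediate (not isolated)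
16 | (2S,3S)-5-bromo-3-[3,5-bis(triisopropylsilyloxy)phenyl]-2-[4-(triisopropylsilyloxy)phenyl]-2,3-dihydro-1-benzofuran (trans) | CC(C)[Si](Oc1ccc([C@H]2Oc3ccc(Br)cc3[C@@H]2c2cc(O[Si](C(C)C)(C(C)C)C(C)C)cc(O[Si](C(C)C)(C(C)C)C(C)C)c2)cc1)(C(C)C)C(C)C | intermediate
17 | 3,5-dihydroxybenzaldehyde | O=Cc1cc(O)cc(O)c1 | starting material
18 | 3,5-bis(triisopropylsilyloxy)benzaldehyde | CC(C)[Si](Oc1cc(C=O)cc(O[Si](C(C)C)(C(C)C)C(C)C)c1)(C(C)C)C(C)C | intermediate
19 | 1-ethenyl-3,5-bis(triisopropylsilyloxy)benzene | C=Cc1cc(O[Si](C(C)C)(C(C)C)C(C)C)cc(O[Si](C(C)C)(C(C)C)C(C)C)c1 | intermediate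
20 | (2S,3S)-trans-delta-viniferin pentakis(triisopropylsilyl) ether, E-alkene | CC(C)[Si](Oc1ccc([C@H]2Oc3ccc(/C=C/c4cc(O[Si](C(C)C)(C(C)C)C(C)C)cc(O[Si](C(C)C)(C(C)C)C(C)C)c4)cc3[C@@H]2c2cc(O[Si](C(C)C)(C(C)C)C(C)C)cc(O[Si](C(C)C)(C(C)C)C(C)C)c2)cc1)(C(C)C)C(C)C | intermediate
21 | (2S,3S)-trans-delta-viniferin | Oc1ccc([C@H]2Oc3ccc(/C=C/c4cc(O)cc(O)c4)cc3[C@@H]2c2cc(O)cc(O)c2)cc1 | target

**Totals**
Total step count: 12. Longest linear sequence: 7 steps (steps 4, 5, 6, 7, 8, 11, 12, from 4-hydroxybenzaldehyde).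

**Three steps most likely to fail**

Step 8 (level and sense of asymmetric induction and trans/cis ratio with this electron-rich, semi-stabilised ylide are not proven; competing O- or S-benzylation by the salt is possible). Fallback: give up asymmetric induction and resolve. Setting out from bromide 10 and sulfone 6, tetrahydrothiophene is alkylated with 10 (NaBF4, acetone) to 1-[4-(triisopropylsilyloxy)benzyl]thiolan-1-ium tetrafluoroborate F1. F1 and 6 under the same carbonate conditions give the racemic trans-5-bromo-2,3-diaryl-2,3-dihydrobenzofuran F2. Preparative chiral SFC on an amylose phase separates the enantiomers and the route is rejoined at 16.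

Step 7 (the p-silyloxybenzyl bromide and its sulfonium salt ionise easily and may hydrolyse or revert). Fallback: bypass the halide. Setting out from alcohol 9 and sulfide 11, Tf2O and 2,6-lutidine in CH2Cl2 at −78 °C form the benzylic triflate in the presence of the sulfide, giving (1R,4R,5R,6R)-4,7,7-trimethyl-6-[4-(triisopropylsilyloxy)benzyl]-6-thiabicyclo[3.2.1]octan-6-ium trifluoromethanesulfonate F3. F3 is used crude with 6 and Cs2CO3 as in step 8, and the route is rejoined at 16.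

Step 11 (slow oxidative addition of the electron-rich aryl bromide, and branched or Z by-products). Fallback: fix the alkene geometry before the coupling. Setting out from styrene 19, cross-metathesis with vinylboronic acid pinacol ester (Grubbs II, CH2Cl2, 40 °C) gives 2-{(E)-2-[3,5-bis(triisopropylsilyloxy)phenyl]ethenyl}-4,4,5,5-tetramethyl-1,3,2-dioxaborolane F4. Suzuki–Miyaura coupling of F4 with bromide 16 (Pd(dppf)Cl2, K3PO4, dioxane–H2O, 70 °C) rejoins the route at 20.

**Further compounds**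
F1 | step 8 | 1-[4-(triisopropylsilyloxy)benzyl]thiolan-1-ium tetrafluoroborate | CC(C)[Si](Oc1ccc(C[S+]2CCCC2)cc1)(C(C)C)C(C)C.F[B-](F)(F)F
F2 | step 8 | rac-(2S*,3S*)-5-bromo-3-[3,5-bis(triisopropylsilyloxy)phenyl]-2-[4-(triisopropylsilyloxy)phenyl]-2,3-dihydro-1-benzofuran (racemate, trans; one enantiomer drawn) | CC(C)[Si](Oc1ccc([C@H]2Oc3ccc(Br)cc3[C@@H]2c2cc(O[Si](C(C)C)(C(C)C)C(C)C)cc(O[Si](C(C)C)(C(C)C)C(C)C)c2)cc1)(C(C)C)C(C)C
F3 | step 7 | (1R,4R,5R,6R)-4,7,7-trimethyl-6-[4-(triisopropylsilyloxy)benzyl]-6-thiabicyclo[3.2.1]octan-6-ium trifluoromethanesulfonate | C[C@@H]1CC[C@@H]2C[C@H]1[S@@+](Cc1ccc(O[Si](C(C)C)(C(C)C)C(C)C)cc1)C2(C)C.[O-]S(=O)(=O)C(F)(F)F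
F4 | step 11 | 2-{(E)-2-[3,5-bis(triisopropylsilyloxy)phenyl]ethenyl}-4,4,5,5-tetramethyl-1,3,2-dioxaborolane | CC(C)[Si](Oc1cc(/C=C/B2OC(C)(C)C(C)(C)O2)cc(O[Si](C(C)C)(C(C)C)C(C)C)c1)(C(C)C)C(C)C
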